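The numbers in the tables come from a simulation for substances that don't exist.

A fall that looks straight tempts one to read a constant rate, and a constant rate cannot be carried to a flask with another charge. So I tested the straightness of the ochre run before using it.

all flasks: gas phase 12 mM (held)
- ochre: starting material 0.52 M; protic impurity 0.052 M; run made earlier
- flask: starting material 0.26 M; protic impurity 0.0520 M; time 6.0 d

ochre run (percent of the starting material charged)

| time / h | target / % | starting material / % |
|---|---|---|
| 2.00 | 3.9 | 87.4 |
| 6.00 | 9.2 | 79.5 |
| 10.0 | 13.3 | 71.8 |
| 15.0 | 16.6 | 64.6 |
| 20.0 | 19.4 | 58.3 |
| 30.0 | 20.6 | 45.0 |

(each reading ± 0.5 percentage points)

- at the start none of the gas is dissolved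
- reactions considered so far: target <-> isomer of the product; dissolved gas + target -> over-reacted product; dissolved gas -> decomposed reagent; starting material + dissolved gas -> target; starting material + protic impurity -> quenched substrate; gas phase <-> dissolved gas

- north-east: doubling the transfer coefficient of the gas phase, all else as stated
- west: doubling the saturation concentration of gas phase, all else as stated

- the target standing at 6.0 d, as a percentage of the starting material charged
- the change that raises the amount of target at 6.0 d, in percent of the starting material charged most ("none" if none brings more than 2 percentage points) (north-east / west / none)
- amount of target at 6.0 d, in percent of the starting material charged, after north-east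

I read the starting-material column of the ochre run in two stretches. From the first row to the third, c(starting material) lost 16 percentage points in 0.333 d; from the third to the last it lost 27 points in 0.833 d. The fall slows, but its logarithmic slope barely moves: 0.0246 /h, then 0.0234 /h. I therefore read it as pseudo-first-order, with 0.0237 /h over the whole span.

I assumed that this constant holds in the flask, so the turnovers, the constant times the time, come to 3.41. Taken one to one, the protic impurity claims 20.0% of the flask's charge. What I expected to remain was that charge less the claim, times exp(−turnovers): 2.63%.

The target column is harder. Between the last two rows target gained 1.2 points while starting material lost 13 points, so target passes material on. This reckoning of starting material gave me no figure for target. Set beside a margin of 2 points, the 2.63% left to convert did not rule out either change.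

The forecast gave 4%, 2% after north-east and none as the best change, holding that “I see no reverse flux, so I expect little remains”.

    target ⇌ isomer of the product (K = 2.66, k = 0.0507 /h)
    dissolved gas + target → over-reacted product (k = 1.45 /M/h)
    dissolved gas → decomposed reagent (k = 0.225 /h)
    starting material + dissolved gas → target (k = 2.81 /M/h)
    starting material + protic impurity → quenched substrate (k = 3.95 /M/h)
    gas phase ⇌ dissolved gas, rate k6*(csat - [dissolved gas]) (kL = 2.79 /h)

The flask gave 11.2% of target, and 10.6% after north-east, so the best change is none: north-east moved target by −0.61 points and west by −5.9 points. At 6.00 d, target was being made at 0.721 of the rate at which it was used up, each step taken net. My 2.63% of starting material stood against 1.2% in the flask. A neighbouring flask, differing only in holding 0.13 M of protic impurity, has the same 3.41 turnovers, which reckons to 1.65%; it held 0.65%.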